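A one-step picture, X with D to E, turns the whole charge of X into E, but the teal run holds 50.5% as E at 30.0 s while X is down to 2.0%, so more steps are at work.

| flask | X | D | remark | time |
|---|---|---|---|---|
| teal | 0.80 M (fed, over 8.0 s) | 1.2 M | run made earlier |  |
| summer | 0.80 M (fed, over 8.0 s) | 0.800 M |  | 2.0 min |
| spring | 0.80 M (fed, over 8.0 s) | 1.50 M |  | 2.0 min |
| dusk | 0.80 M (fed, over 8.0 s) | 3.00 M |  | 2.0 min |

Each X taken by either X step costs one D, so taking the X steps as finished leaves spare D, the charge of D less the charge of X. In teal that is 0.400 M.

teal run (percent of the X charged)

| time / s | E / % | X / % |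
|---|---|---|
| 30.0 | 50.5 | 2.0 |
| 60.0 | 48.3 | 0.4 |
| 90.0 | 45.8 | 0.2 |
| 120 | 42.9 | 0 |

(each reading ± 0.3 percentage points)

After 30.0 s the teal E falls by 7.6 percentage points, and among the steps thought possible D + E to L is the one that consumes E, so the fall is read as that step. With spare D standing by, this reads as a pseudo-first-order loss of E. Divided by the spare D, taken as constant at its reckoned value, it gives the E-loss constant, the fractional loss of E per second per unit concentration of spare D, read from teal as 0.00453 L mol⁻¹ s⁻¹.

- steps thought possible: D + E -> L; X + D -> E; X <-> G; X + D -> Z
- "hardly changes" means that all values lie within two and a half points (for a concentration: within two and a half percent of the largest)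

- amount of E at the end, in percent of the X charged for summer, spring, dusk, in this order
- the shape of the row from first to last (rises all the way / rises, then falls / falls, then rises / falls all the way / hardly changes)

The reckoning here commits to the loss of E and leaves the split of X between E and Z open. Summer has 0 M of spare D, so E in summer should stop falling once X is used. Spring has 0.700 M, which gives E a half-life of 219 s. Dusk has 2.20 M, which gives a shorter half-life of 69.5 s.

The forecast does fix a split, saying “the split between E and Z should not depend on D”. It gives 48.5%, 37% and 17%, a row that falls all the way.

The flask gives 35.6%, 41.5% and 21.0%, so the row rises, then falls.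

    D + E → L (k = 0.00630 L mol⁻¹ s⁻¹)
    X + D → E (k = 0.130 L mol⁻¹ s⁻¹)
    X ⇌ G (K = 0.560, k = 0.0110 s⁻¹)
    X + D → Z, rate k4*[X] as long as [D] is above zero (k = 0.0740 s⁻¹)

Z at the end stands at 61.1% in summer, 34.8% in spring and 18.2% in dusk, so the split of X moves with the charge of D. The E-loss constant is put to the later minute, with the spare D as reckoned from the charges. In dusk, E goes from 40.7% at 1.00 min to 21.0% at 2.00 min, a factor of 0.516 against the reckoned 0.550. In spring, E goes from 50.6% to 41.5% over the same minute, a factor of 0.820 against the reckoned 0.827.

The data were generated by integration with made-up constants, and the scatter is random.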